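## Analysis of the target

The target 6 is oxacyclohentriacontan-2-one (triacontan-30-olide), C30H58O2: one 31-membered ring made of the ester oxygen, the carbonyl carbon C1 and the twenty-nine methylene carbons C2 to C30, numbered along the chain from the carbonyl to the oxygen-bearing C30. It has no stereocentre, no double bond and no substituent, so nothing has to be set or related; the task is ring construction and an exact carbon count. The only sensitive group is the lactone, which is open to hydrolysis, to transesterification (ring opening and oligomerisation) and to hydride or organometallic reagents. Three things make the synthesis hard. The chain has no conformational bias, so closing an open C30 precursor is an entropically unassisted 31-membered cyclisation that competes with oligomerisation. No C30 chain with two different ends is commercial, so such a precursor must first be assembled. Homologues with one CH2 more or less, and cyclic dimers, are almost inseparable from 6, so the carbon count must be fixed by construction. The feature the route exploits is arithmetic: the bond C15–C16 (or, equivalently, C16–C17) divides the methylene chain into arcs of 14 and 15 CH2 groups, which together with C1 are the carbon skeletons of a 15-membered and a 16-membered carbocyclic ketone less one carbonyl carbon (30 = 15 + 16 − 1). The ester unit C1(=O)–O is what remains of two peroxide-bridged ketone carbonyls after one is expelled as carbon dioxide, so the 31-membered ring is made from two ready-made carbocycles by a fragmentation and recombination that forms C15–C16 and O–C30 in one operation.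

## Retrosynthetic reasoning

**6 back to 5.** The lactone 6 is cut at the alkyl–oxygen bond O–C30, and the carboxyl carbon that the forward step loses is put back on C30. This gives the 33-membered cyclic diacyl peroxide 5 (1,2-dioxacyclotritriacontane-3,33-dione), in which the future lactone oxygen and C30 sit next to each other across an O–O bond. The cut is placed at O–C30 and not at the acyl bond C1–O, because an acyl–oxygen cut only leads back to an open hydroxy acid. The alkyl–oxygen bond can instead be made by recombination of an acyloxy and an alkyl radical that are born as neighbours when 5 breaks down. The gain is a final ring closure that needs neither dilution nor an activating reagent; the forward reaction has to lose exactly one carboxyl carbon.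

**5 back to 4.** The peroxide 5 is cut at C15–C16 (numbering of 6), and each of the two carbons is reconnected to the carbonyl carbon at the other end of its own arc. This turns 5 into its constitutional isomer 4, the 1,2,4,5-tetraoxane that carries a spiro-cyclopentadecane and a spiro-cyclohexadecane. C15–C16 is chosen because it is the one place along the 29 methylenes where the two arcs, each with its carbonyl carbon, become rings of 15 and 16 carbons, the sizes of two commercial ketones. Any other bond would call for ring sizes such as 12 + 19 or 14 + 17. The gain is that all thirty carbons and the whole macrocycle come from two existing rings, with no open-chain C30 intermediate. The forward reaction is a thermal O–O homolysis, a twofold ring-opening β-scission and a recombination of the two radical ends.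

**4 back to 2 and 3.** The tetraoxane 4 is cut at both C–O bonds of the spiro carbon of its 16-membered ring, which gives the geminal dihydroperoxide 2 (1,1-dihydroperoxycyclopentadecane) and the ketone 3 (cyclohexadecanone). Building 4 from a preformed dihydroperoxide of one ketone and the other ketone is what pairs one 15-membered with one 16-membered ring. The symmetrical peroxides must be avoided, because they would end as the C29 and C31 homologues of 6. The forward reaction is an acid-catalysed cyclocondensation that must run without peroxide exchange.

**2 back to 1.** The two C–OOH bonds of 2 are cut to the ketone 1 (cyclopentadecanone). The forward reaction is a twofold perhydration of the carbonyl group with the oxidant of step 1.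

## Alternatives that were turned down

Alternative 1: This is the textbook disconnection. The acyl bond C1–O is cut to 30-hydroxytriacontanoic acid A1, which is closed by macrolactonisation of the activated acid (Yamaguchi or Corey–Nicolaou conditions, syringe-pump dilution). It was turned down because A1 is not commercial. It must be assembled from two pieces of about fifteen carbons by a C–C coupling with differentiated chain ends, some five to seven steps. The key step then still faces an unbiased 31-membered closure, in which cyclic dimer and linear oligomers form by the same mechanism and are hard to remove. The key step would build none of the carbon chain.

Alternative 2: The bond C15–C16 is cut with the ester already in place and closed electrochemically, by twofold anodic decarboxylation (intramolecular Kolbe coupling) of the ester-tethered diacid 16-[(15-carboxypentadecanoyl)oxy]hexadecanoic acid A2. One esterification of two commercial C16 acids would give A2. It was turned down on mechanistic grounds. Kolbe radicals arise in a dense carboxylate layer at the anode at high current density, and the two carboxylates of one molecule are not discharged at the same moment. The first radical therefore meets a radical of a neighbouring molecule sooner than its own far end, and chain extension to linear oligo-esters is expected. Dilution, which ring closure would need, favours further oxidation of the radical to the cation. The chosen route keeps the idea of a radical recombination at C15–C16 but generates both radical centres at once and side by side.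

Alternative 3: The ring oxygen is inserted last, by Baeyer–Villiger oxidation of cyclotriacontanone A3 with a peracid, which places the oxygen between C1 and C30. A3 is symmetrical, so there is no question of regiochemistry. It was turned down because the single-atom insertion solves nothing of the real problem. A3 is a 30-membered carbocycle whose preparation needs an open-chain precursor of thirty or more carbons, an unassisted macrocyclisation at a C–C bond, and further steps to delete the functional group that this closure leaves behind. Large unstrained ketones are also slow in the Baeyer–Villiger reaction, and the step count would exceed that of Alternative 1.

Ring-closing olefin metathesis followed by hydrogenation is not among the rejected alternatives because it is kept as the fallback for step 3.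

Key step: step 3

Assumption: the SMILES is read as one lactone carbonyl carbon, twenty-nine ring methylene carbons and one ring oxygen (31-membered ring, C30H58O2); the macrocyclic ketones 1 and 3 are taken as commercial musk-grade chemicals.

Remark on handling: 2 and 4 are organic peroxides of low active-oxygen content for their mass. They are kept in solution where possible and handled behind a shield, and 4 is fed slowly into the hot solvent in step 3 so that it never accumulates.

## Route

Step 1
Reactants: 1 cyclopentadecanone
Product: 2 1,1-dihydroperoxycyclopentadecane
Conditions: 50% aq H2O2 (4 equiv), Re2O7 (2 mol %), MeCN/CH2Cl2, rt
Reagents that add atoms: hydrogen peroxide, OO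
Why: Acid-catalysed perhydration (peroxyketalisation) of a ketone: perrhenic acid generated from Re2O7 activates the carbonyl, H2O2 adds twice by way of the hydroxy hydroperoxide, and the excess of H2O2 drives the equilibrium to the geminal dihydroperoxide, as is standard for large-ring ketones. No stereocentre is formed; 2 is purified by chromatography so that no 1 reaches step 2.

Step 2
Reactants: 2 1,1-dihydroperoxycyclopentadecane; 3 cyclohexadecanone
Product: 4 16,17,34,35-tetraoxadispiro[14.2.15.2]pentatriacontane (the 1,2,4,5-tetraoxane with a spiro-cyclopentadecane at C3 and a spiro-cyclohexadecane at C6)
Conditions: Re2O7 (5 mol %), CH2Cl2, rt
Reagents that add atoms: none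
Why: Acid-catalysed cyclocondensation of a geminal dihydroperoxide with a ketone to an unsymmetrical 1,2,4,5-tetraoxane; the six-membered ring closes by attack of the second OOH group on the peroxy-oxocarbenium ion, and preformed 2 with one equivalent of 3 at room temperature pairs one 15-membered with one 16-membered ring. No stereocentre is formed; 4 is checked by mass spectrometry for the absence of the two symmetrical tetraoxanes.

Step 3
Reactants: 4 16,17,34,35-tetraoxadispiro[14.2.15.2]pentatriacontane
Product: 6 oxacyclohentriacontan-2-one (the target), via cyclic hentriacontanedioyl peroxide 5 (not isolated)
Conditions: n-decane (0.02 mol/L), reflux (174 °C), N2, slow addition of 4, 3 h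
Reagents that add atoms: none
Why: Story-type thermal fragmentation and recombination of a dicycloalkylidene diperoxide; the closest known reaction type is the thermolysis of dispiro-1,2,4,5-tetraoxanes of cyclic ketones to the macrolactone that holds one carbon fewer than the two ketones together. Homolysis of one O–O bond of 4 gives a bis(alkoxy) diradical in which each alkoxy radical sits on a carbon bearing a second oxygen, so β-scission of a ring C–C bond is fast and ester-forming and opens the 15- and the 16-membered carbocycle to a diacyl peroxide with two primary alkyl radical ends. These ends were the α-carbons of the two spiro centres and are born a few ångström apart, so they should recombine (alkyl–alkyl, C15–C16 of the target) to the 33-membered diacyl peroxide 5 without dilution. At 174 °C 5 cannot persist: O–O homolysis, loss of one CO2 and recombination of the new primary radical with the remaining acyloxy radical (the ester-forming in-cage recombination known from diacyl peroxides) closes the 31-membered ring at O–C30. Both rings are thus closed by recombination of radical pairs generated inside one molecule and not by polar cyclisation of a free chain, which is why ring size should matter little. No stereocentre is formed, and because 5 is symmetrical about its (CH2)29 chain either carboxyl carbon can be the one lost with the same lactone 6 resulting. The step needs C–C over C–O β-scission (the latter only returns 1 and 3, which are distilled off and recycled) and recombination over disproportionation or hydrogen abstraction (helped by the proximity of the radical ends and an alkane solvent with strong C–H bonds). It also needs loss of one CO2 instead of two, which the substrate does not control, so the C29 cycloalkane that has lost both carboxyl carbons is expected beside 6 and is removed as the hydrocarbon fraction on silica.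

## Compound list

1 | cyclopentadecanone | O=C1CCCCCCCCCCCCCC1 | starting material
2 | 1,1-dihydroperoxycyclopentadecane | OOC1(OO)CCCCCCCCCCCCCC1 | intermediate
3 | cyclohexadecanone | O=C1CCCCCCCCCCCCCCC1 | starting material
4 | 16,17,34,35-tetraoxadispiro[14.2.15.2]pentatriacontane | O1OC2(CCCCCCCCCCCCCC2)OOC13CCCCCCCCCCCCCCC3 | intermediate
5 | 1,2-dioxacyclotritriacontane-3,33-dione (cyclic hentriacontanedioyl peroxide) | O=C1CCCCCCCCCCCCCCCCCCCCCCCCCCCCCC(=O)OO1 | intermediate (not isolated)
6 | oxacyclohentriacontan-2-one (triacontan-30-olide) | O=C1CCCCCCCCCCCCCCCCCCCCCCCCCCCCCO1 | target

All compounds are achiral.

## Step count and least certain steps

Total step count: 3. Longest linear sequence: 3 steps (1 to 2 to 4 to 6); 3 enters in step 2.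

**Step 3 (key step).** The decarboxylation may run past the lactone stage: the second carboxyl carbon is lost before the acyloxy and alkyl radical ends recombine, so that the C29 cycloalkane becomes the main macrocycle. C–O instead of C–C β-scission only returns the two ketones, and disproportionation or hydrogen abstraction of the radical pair gives open-chain material. None of these branches is controlled by the substrate, only by temperature and medium, so 6 should be expected as one of several products. The step is accepted because its precursor costs two steps and the returned ketones are recycled.

Fallback, from 3 back to 6 by known chemistry: Baeyer–Villiger oxidation of 3 (CF3CO3H, Na2HPO4, CH2Cl2) should give oxacycloheptadecan-2-one F1. Ring opening with HBr in AcOH gives 16-bromohexadecanoic acid F2, and E2 elimination with KOtBu in THF gives hexadec-15-enoic acid F3. Half of F3 is reduced with LiAlH4 to hexadec-15-en-1-ol F4. Steglich esterification of F3 with F4 (N,N'-dicyclohexylcarbodiimide, DMAP) gives hexadec-15-en-1-yl hexadec-15-enoate F5. Ring-closing olefin metathesis (second-generation Grubbs catalyst, 1 mmol/L in CH2Cl2, reflux, 1,4-benzoquinone against double-bond migration) gives oxacyclohentriacont-16-en-2-one F6 as an E/Z mixture. Hydrogenation (H2, Pd/C, EtOAc) gives 6.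

**Step 2.** Acid-catalysed peroxide exchange is the main danger: 2 reverts to 1 and H2O2 and the fragments recombine, which would scramble the ring pairing and put symmetrical tetraoxanes beside 4. After step 3 these would appear as the C29 and C31 homologues of 6, which cannot be separated. Over-condensation to larger cyclic peroxides is the second risk.

Fallback, from 2 back to 4: silylation of 2 with N,O-bis(trimethylsilyl)acetamide gives 1,1-bis(trimethylsilylperoxy)cyclopentadecane F7. Cyclocondensation of F7 with 3 under trimethylsilyl triflate in CH2Cl2 at −78 °C then gives 4. At this temperature the silyl peroxide cannot revert to ketone and H2O2, so exchange is suppressed.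

**Step 1.** Perhydration may stop short, because the carbonyl group of a large unstrained and lipophilic ring is a poor electrophile in an aqueous medium. The dihydroperoxide may also condense further with unreacted ketone to peroxide-bridged dimers.

Fallback, from 1 back to 2: ketalisation of 1 (HC(OMe)3, MeOH, TsOH) gives 1,1-dimethoxycyclopentadecane F8. Peroxide exchange of F8 with anhydrous ethereal H2O2 under BF3·OEt2 gives 2. This goes through the oxocarbenium ion under water-free conditions and is driven by the release of methanol.

## Further compounds

F1 | step 3 | oxacycloheptadecan-2-one (hexadecan-16-olide) | O=C1CCCCCCCCCCCCCCCO1
F2 | step 3 | 16-bromohexadecanoic acid | OC(=O)CCCCCCCCCCCCCCCBr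
F3 | step 3 | hexadec-15-enoic acid | OC(=O)CCCCCCCCCCCCCC=C
F4 | step 3 | hexadec-15-en-1-ol | OCCCCCCCCCCCCCCC=C
F5 | step 3 | hexadec-15-en-1-yl hexadec-15-enoate | C=CCCCCCCCCCCCCCC(=O)OCCCCCCCCCCCCCCC=C
F6 | step 3 | oxacyclohentriacont-16-en-2-one (E/Z mixture) | O=C1CCCCCCCCCCCCCC=CCCCCCCCCCCCCCCO1
F7 | step 2 | 1,1-bis(trimethylsilylperoxy)cyclopentadecane | C[Si](C)(C)OOC1(OO[Si](C)(C)C)CCCCCCCCCCCCCC1
F8 | step 1 | 1,1-dimethoxycyclopentadecane | COC1(OC)CCCCCCCCCCCCCC1
A1 | alternative 1 | 30-hydroxytriacontanoic acid | OCCCCCCCCCCCCCCCCCCCCCCCCCCCCCC(=O)O
A2 | alternative 2 | 16-[(15-carboxypentadecanoyl)oxy]hexadecanoic acid | OC(=O)CCCCCCCCCCCCCCC(=O)OCCCCCCCCCCCCCCCC(=O)O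
A3 | alternative 3 | cyclotriacontanone | O=C1CCCCCCCCCCCCCCCCCCCCCCCCCCCCC1
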